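The data were generated by integration from invented constants.

Count first, said the chair.

| flask | starting material | temperature | remark | time |
|---|---|---|---|---|
| cedar | 0.074 M | 102 °C | run made earlier |  |
| larch | 0.17 M | 119 °C | run made earlier |  |
| Friday's | 0.11 M | 95 °C |  | 2.0 min |
| Tuesday's | 0.11 M | 125 °C |  | 2.0 min |
| Saturday's | 0.11 M | 110 °C |  | 2.0 min |

- cedar (time / s: target / %, starting material / %): 10.0: 9.6, 26.4; 15.0: 9.7, 18.7; 25.0: 14.2, 9.2; 40.0: 16.3, 6.9; 60.0: 17.6, 4.9; 80.0: 19.3, 2.0
- larch (time / s: target / %, starting material / %): 10.0: 16.4, 5.4; 12.0: 16.6, 5.7; 20.0: 18.3, 2.8; 25.0: 18.2, 1.1

(readings scatter by 1 percentage point)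

1. the flask with the highest amount of target, in percent of the starting material charged ("all alike" if they lie within 1.5 percentage points) (Friday's / Tuesday's / Saturday's / all alike)
2. final target, as a percentage of the starting material charged, in Friday's
3. final target, as a percentage of the starting material charged, in Tuesday's
4. final target, as a percentage of the starting material charged, in Saturday's

- percentages count the starting material that a species holds: one self-condensation product counts as two
- steps that have been proposed: starting material -> side product; 2 starting material -> self-condensation product; starting material -> target

The chair asked whether 2.0 min is long for these flasks. Keeping the minutes, I offered my own count. At the cedar run's first reading, 73.6 % of the charge was lost, far more than the 9.6 % found as target, so I took pairing of starting material as the main loss. Where the loss goes in pairs and the temperature is held, N, the ratio of lost to left, grows in step with charge C and time t, and N then counts first half-lives. That reading gives the turnover constant g = N/(Ct), 3.77 /M/s, which carries the scatter of one reading.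

Friday's, colder than the other two flasks, then counts N = 49.7 turnovers, far above one, leaving 1.97 %. I noted that g was read at 102 °C, warmer than Friday's, and that my count ignores this.

The bench chemist took this to mean that, on this count, Friday's stops close to its end share of target, the selectivity of that flask, with 1.97 % of the charge still to be split. Cedar's last reading showed 19.3 % target and larch's 18.2 %, 1.1 percentage points apart, although larch was richer and hotter.

The forecaster argued that “selectivity improves as the starting material thins out” and, from the two runs, that heat favours the target. The forecast named Tuesday's as the best flask. It gave 11 % (8.5 % to 13.5 %) for Friday's, 29 % (22 % to 34 %) for Tuesday's and 20 % (17 % to 23 %) for Saturday's.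

The simulation gave the most target in Tuesday's: 30.2 % in Tuesday's, against 20.3 % in Saturday's and 11.3 % in Friday's.

    starting material → side product (k = 0.00289 /s, Ea = 125 kJ/mol)
    2 starting material → self-condensation product (k = 2.15 /M/s, Ea = 48.0 kJ/mol)
    starting material → target (k = 0.0380 /s, Ea = 105 kJ/mol)
    (constants at 110 °C)

Friday's held 1.5 % starting material at 2.00 min against the 1.97 % counted, and left for 20.0 min it reached 12.5 % target. A neighbour of Friday's, charged at 0.044 M, counts 19.9 turnovers and so 4.78 % left; it held 3.6 % starting material and 20.1 % target.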